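**Retrosynthetic overview**

1. Ciwujiatone ⇐ buffered desilylation ⇐ DDQ opening of a temporary second oxolane (ring D) of a 2,6-diaryl-3,7-dioxabicyclo[3.3.0]octane at its phenolic benzylic C–O bond; this unveils the aryl ketone and the CH2OH together.
2. Bicycle ⇐ acyclic epoxy cinnamyl ether by a Cp2TiCl radical cascade: ring C (the oxolane of the target) closes first by forming the C-3–C-4 bond, then ring D closes by C–O bond formation on adding iodine.
3. Feature that makes the key step possible (oxolane numbered O-1, C-2 with aryl A, C-3 with CH2OH, C-4 with the aroyl carbon of aryl B, C-5): C-3 and its CH2O carbon are the two carbons of a terminal epoxide, C-4 and its exocyclic benzylic carbon are the two carbons of a styrene, and C-2–O-1–C-5 tethers them as a 3-oxahex-5-enyl radical. The C-3–C-4 bond is the β–β′ bond between two sinapyl C6–C3 units, made by radical addition as in lignan biosynthesis, and the CH2OH is cis to the benzylic carbon, so it can bridge it as ring D.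
4. Epoxy ether ⇐ Williamson union of an erythro epoxy alcohol (Sharpless kinetic resolution, sets C-2) with a cinnamyl bromide; both C6–C3 halves come from syringaldehyde.

Key step: step 8

Assumption: the iodine-induced closure of ring D is taken to give the exo-aryl (syringaresinol-type) configuration at the new benzylic carbon; this centre is erased in step 10, so either epimer serves.

**Route**

Step 1
Reactants: 1 syringaldehyde (4-hydroxy-3,5-dimethoxybenzaldehyde)
Product: 2 3,5-dimethoxy-4-[(triisopropylsilyl)oxy]benzaldehyde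
Conditions: TIPSCl (1.3 equiv), imidazole (2.5 equiv), DMAP (cat.), DMF, 40 °C
Reagents that add atoms: triisopropylsilyl chloride, CC(C)[Si](Cl)(C(C)C)C(C)C
Why: O-silylation of the phenol; the bulky silyl ether is chosen to survive the Grignard, alkoxide, Cp2TiCl, hydrogenolysis and DDQ steps and to leave last under buffered fluoride.

Step 2
Reactants: 2 3,5-dimethoxy-4-[(triisopropylsilyl)oxy]benzaldehyde
Product: 3 rac-1-{3,5-dimethoxy-4-[(triisopropylsilyl)oxy]phenyl}prop-2-en-1-ol
Conditions: CH2=CHMgBr (1.2 equiv), THF, −78 to 0 °C; then aqueous work-up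
Reagents that add atoms: vinylmagnesium bromide, C=C[Mg]Br
Why: Grignard 1,2-addition to the aldehyde; the new carbinol stereocentre is formed racemic and is resolved in step 3.

Step 3
Reactants: 3 rac-1-{3,5-dimethoxy-4-[(triisopropylsilyl)oxy]phenyl}prop-2-en-1-ol
Product: 4 (R)-{3,5-dimethoxy-4-[(triisopropylsilyl)oxy]phenyl}[(S)-oxiran-2-yl]methanol (erythro epoxy alcohol)
Conditions: Ti(OiPr)4 (0.15 equiv), D-(−)-diisopropyl tartrate (0.2 equiv), t-BuOOH (0.45 equiv), 4 Å MS, CH2Cl2, −20 °C
Reagents that add atoms: tert-butyl hydroperoxide, CC(C)(C)OO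
Why: Sharpless kinetic resolution: with the D-(−)-tartrate ligand the (S)-enantiomer of the aryl vinyl carbinol should be epoxidised much faster than the (R)-enantiomer and with erythro selectivity, so at under half conversion 4 should form in high enantiomeric purity while the unreacted (R)-enantiomer of 3 is separated; the carbinol carbon becomes C-2 of ring C (its descriptor changes from S to R only through the priority change), and the new epoxide stereocentre is erased in step 8.

Step 4
Reactants: 1 syringaldehyde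
Product: 5 4-(benzyloxy)-3,5-dimethoxybenzaldehyde
Conditions: BnBr (1.1 equiv), K2CO3 (1.5 equiv), DMF, 60 °C
Reagents that add atoms: benzyl bromide, BrCc1ccccc1
Why: Williamson O-benzylation of the phenoxide; the benzyl ether on aryl B is orthogonal to the silyl ether on aryl A and can be removed alone before the oxidation.

Step 5
Reactants: 5 4-(benzyloxy)-3,5-dimethoxybenzaldehyde
Product: 6 rac-1-[4-(benzyloxy)-3,5-dimethoxyphenyl]prop-2-en-1-ol
Conditions: CH2=CHMgBr (1.2 equiv), THF, −78 to 0 °C; then aqueous work-up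
Reagents that add atoms: vinylmagnesium bromide, C=C[Mg]Br
Why: Grignard 1,2-addition; the racemic stereocentre does not matter because it is destroyed in step 6.

Step 6
Reactants: 6 rac-1-[4-(benzyloxy)-3,5-dimethoxyphenyl]prop-2-en-1-ol
Product: 7 (E)-2-(benzyloxy)-5-(3-bromoprop-1-en-1-yl)-1,3-dimethoxybenzene
Conditions: PBr3 (0.4 equiv), Et2O, 0 °C; used crude at once
Reagents that add atoms: phosphorus tribromide, BrP(Br)Br
Why: Bromination of the secondary benzylic allylic alcohol with allylic transposition (SN2′ or ion-pair collapse) should give the conjugated primary E-cinnamyl bromide, the thermodynamically favoured isomer.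

Step 7
Reactants: 4 (R)-{3,5-dimethoxy-4-[(triisopropylsilyl)oxy]phenyl}[(S)-oxiran-2-yl]methanol; 7 (E)-2-(benzyloxy)-5-(3-bromoprop-1-en-1-yl)-1,3-dimethoxybenzene
Product: 8 (S)-2-[(R)-{[(E)-3-(4-(benzyloxy)-3,5-dimethoxyphenyl)prop-2-en-1-yl]oxy}{3,5-dimethoxy-4-[(triisopropylsilyl)oxy]phenyl}methyl]oxirane
Conditions: NaH (1.1 equiv), THF/DMF, 0 °C; then 7 (1.2 equiv), Bu4NI (0.1 equiv), 0 °C to rt
Reagents that add atoms: none
Why: Williamson etherification: the sodium alkoxide of 4 attacks the primary allylic bromide by SN2, the C–O bond at the carbinol stereocentre is not broken so its configuration is retained, and low temperature in an aprotic medium should hold back Payne rearrangement.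

Step 8
Reactants: 8 (S)-2-[(R)-{[(E)-3-(4-(benzyloxy)-3,5-dimethoxyphenyl)prop-2-en-1-yl]oxy}{3,5-dimethoxy-4-[(triisopropylsilyl)oxy]phenyl}methyl]oxirane
Product: 12 (1S,3aR,4S,6aR)-1-[4-(benzyloxy)-3,5-dimethoxyphenyl]-4-{3,5-dimethoxy-4-[(triisopropylsilyl)oxy]phenyl}tetrahydro-1H,3H-furo[3,4-c]furan, via titanoxy radical 9 (not isolated), via benzylic titanium species 10 (not isolated), via benzylic iodide 11 (not isolated)
Conditions: Cp2TiCl2 (2.5 equiv), Zn dust, THF, rt (green Cp2TiCl, filtered from Zn), added dropwise to 8 (dilute in THF), rt; then I2 (1.5 equiv), THF, rt to 40 °C; aq. Na2S2O3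
Reagents that add atoms: none
Why: Cp2TiCl (trivalent titanium) opens the epoxide of 8 by single-electron transfer at its more substituted C–O bond (Nugent–RajanBabu opening) to give the secondary β-titanoxy radical 9, which adds 5-exo-trig to the proximal styrene carbon of the cinnamyl ether and so makes the C-3–C-4 bond of ring C; a second Cp2TiCl captures the benzylic radical to give 10, iodine converts the C–Ti bond into benzylic iodide 11, and the neighbouring titanium alkoxide displaces iodide through the alkoxyaryl-stabilised benzylic cation to close ring D. The closest known reaction type is the titanocene-mediated radical cyclisation of epoxy cinnamyl ethers with iodine work-up, which is established for 2,6-diaryl-3,7-dioxabicyclo[3.3.0]octane lignans. Ring C closes in the 5-exo-trig radical mode and ring D in the 5-exo-tet mode by C–O bond formation. C-2 (set in step 3) controls C-3 and C-4 through the chair-like transition state of the 3-oxahex-5-enyl radical, in which aryl A is pseudo-equatorial, the CH2O–Ti group on the radical carbon is anti to it (2,3-trans) and the styrene adds cis to that group (3,4-cis); the benzylic carbon of ring D should take the exo-aryl configuration on the convex face but is erased in step 10. The step needs 5-exo over 6-endo closure and cyclisation faster than reduction of 9 to an organotitanium that would eliminate to an alkene; the benzylic stabilisation of the adduct radical by aryl B secures the first and dropwise addition of Cp2TiCl to dilute 8 the second. Because C-3 passes through a planar radical, the configuration of the epoxide carbon of 8 does not matter.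

Step 9
Reactants: 12 (1S,3aR,4S,6aR)-1-[4-(benzyloxy)-3,5-dimethoxyphenyl]-4-{3,5-dimethoxy-4-[(triisopropylsilyl)oxy]phenyl}tetrahydro-1H,3H-furo[3,4-c]furan
Product: 13 4-[(1S,3aR,4S,6aR)-4-{3,5-dimethoxy-4-[(triisopropylsilyl)oxy]phenyl}tetrahydro-1H,3H-furo[3,4-c]furan-1-yl]-2,6-dimethoxyphenol
Conditions: H2 (1 atm), 10% Pd/C, EtOAc, rt, stopped at full conversion
Reagents that add atoms: none
Why: Hydrogenolysis of the aryl benzyl ether should be much faster than cleavage of the dialkyl benzylic C–O bonds of rings C and D, the silyl ether is inert, and no stereocentre is touched.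

Step 10
Reactants: 13 4-[(1S,3aR,4S,6aR)-4-{3,5-dimethoxy-4-[(triisopropylsilyl)oxy]phenyl}tetrahydro-1H,3H-furo[3,4-c]furan-1-yl]-2,6-dimethoxyphenol
Product: 15 [(2S,3R,4R)-2-{3,5-dimethoxy-4-[(triisopropylsilyl)oxy]phenyl}-3-(hydroxymethyl)oxolan-4-yl](4-hydroxy-3,5-dimethoxyphenyl)methanone, via cyclic hemiketal 14 (not isolated)
Conditions: DDQ (1.2 equiv), CH2Cl2/H2O (10:1), 0 °C to rt
Reagents that add atoms: water, O
Why: DDQ oxidation of a para-hydroxybenzylic ether: formal hydride abstraction at the benzylic C–H of ring D para to the free phenol gives an alkoxy-substituted quinone methide, water adds to give hemiketal 14, and ring–chain opening releases the aryl ketone and the CH2OH; the free phenol on aryl B against the silyl ether on aryl A secures the site selectivity, and C-3/C-4 stay cis because no base is present and even a transient enol ether of ring D would reprotonate on the convex face of the cis-fused bicycle.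

Step 11
Reactants: 15 [(2S,3R,4R)-2-{3,5-dimethoxy-4-[(triisopropylsilyl)oxy]phenyl}-3-(hydroxymethyl)oxolan-4-yl](4-hydroxy-3,5-dimethoxyphenyl)methanone
Product: 16 ciwujiatone, (4-hydroxy-3,5-dimethoxyphenyl)[(2S,3R,4R)-2-(4-hydroxy-3,5-dimethoxyphenyl)-3-(hydroxymethyl)oxolan-4-yl]methanone
Conditions: Bu4NF (1.2 equiv), AcOH (2 equiv), THF, 0 °C
Reagents that add atoms: none
Why: Fluoride cleavage of the aryl silyl ether, buffered with AcOH so that the C-4 stereocentre α to the ketone is not epimerised and the β-alkoxy ketone does not ring-open by retro-oxa-Michael reaction.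

**Compound list**

1 | syringaldehyde (4-hydroxy-3,5-dimethoxybenzaldehyde) | COc1cc(C=O)cc(OC)c1O | starting material
2 | 3,5-dimethoxy-4-[(triisopropylsilyl)oxy]benzaldehyde | COc1cc(C=O)cc(OC)c1O[Si](C(C)C)(C(C)C)C(C)C | intermediate
3 | rac-1-{3,5-dimethoxy-4-[(triisopropylsilyl)oxy]phenyl}prop-2-en-1-ol | COc1cc(C(O)C=C)cc(OC)c1O[Si](C(C)C)(C(C)C)C(C)C | intermediate
4 | (R)-{3,5-dimethoxy-4-[(triisopropylsilyl)oxy]phenyl}[(S)-oxiran-2-yl]methanol | O[C@H](c1cc(OC)c(O[Si](C(C)C)(C(C)C)C(C)C)c(OC)c1)[C@@H]1CO1 | intermediate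
5 | 4-(benzyloxy)-3,5-dimethoxybenzaldehyde | COc1cc(C=O)cc(OC)c1OCc1ccccc1 | intermediate
6 | rac-1-[4-(benzyloxy)-3,5-dimethoxyphenyl]prop-2-en-1-ol | COc1cc(C(O)C=C)cc(OC)c1OCc1ccccc1 | intermediate
7 | (E)-2-(benzyloxy)-5-(3-bromoprop-1-en-1-yl)-1,3-dimethoxybenzene | COc1cc(/C=C/CBr)cc(OC)c1OCc1ccccc1 | intermediate
8 | (S)-2-[(R)-{[(E)-3-(4-(benzyloxy)-3,5-dimethoxyphenyl)prop-2-en-1-yl]oxy}{3,5-dimethoxy-4-[(triisopropylsilyl)oxy]phenyl}methyl]oxirane | COc1cc(/C=C/CO[C@H](c2cc(OC)c(O[Si](C(C)C)(C(C)C)C(C)C)c(OC)c2)[C@@H]2CO2)cc(OC)c1OCc1ccccc1 | intermediate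
9 | open-chain β-titanoxy radical: the propan-2-yl radical from 8 carrying Cp2Ti(Cl)O on C-3 and the aryl A and cinnamyloxy groups on C-1 (configuration at C-1 as in 8) | COc1cc(/C=C/CO[C@H](c2cc(OC)c(O[Si](C(C)C)(C(C)C)C(C)C)c(OC)c2)[CH]CO[Ti](Cl)(C2C=CC=C2)C2C=CC=C2)cc(OC)c1OCc1ccccc1 | intermediate
10 | cyclised bis-titanium species: (2S,3R,4R)-2-(aryl A)oxolane with CH2O–TiCp2Cl on C-3 and CH(aryl B)–TiCp2Cl on C-4 (benzylic configuration undefined) | COc1cc(C([Ti](Cl)(C2C=CC=C2)C2C=CC=C2)[C@H]2CO[C@H](c3cc(OC)c(O[Si](C(C)C)(C(C)C)C(C)C)c(OC)c3)[C@H]2CO[Ti](Cl)(C3C=CC=C3)C3C=CC=C3)cc(OC)c1OCc1ccccc1 | intermediate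
11 | benzylic iodide: (2S,3R,4R)-2-(aryl A)oxolane with CH2O–TiCp2Cl on C-3 and CH(I)(aryl B) on C-4 (benzylic configuration undefined) | COc1cc(C(I)[C@H]2CO[C@H](c3cc(OC)c(O[Si](C(C)C)(C(C)C)C(C)C)c(OC)c3)[C@H]2CO[Ti](Cl)(C3C=CC=C3)C3C=CC=C3)cc(OC)c1OCc1ccccc1 | intermediate
12 | (1S,3aR,4S,6aR)-1-[4-(benzyloxy)-3,5-dimethoxyphenyl]-4-{3,5-dimethoxy-4-[(triisopropylsilyl)oxy]phenyl}tetrahydro-1H,3H-furo[3,4-c]furan | COc1cc(cc(OC)c1OCc1ccccc1)[C@H]1OC[C@@H]2[C@@H](c3cc(OC)c(O[Si](C(C)C)(C(C)C)C(C)C)c(OC)c3)OC[C@H]12 | intermediate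
13 | 4-[(1S,3aR,4S,6aR)-4-{3,5-dimethoxy-4-[(triisopropylsilyl)oxy]phenyl}tetrahydro-1H,3H-furo[3,4-c]furan-1-yl]-2,6-dimethoxyphenol | COc1cc(cc(OC)c1O)[C@H]1OC[C@@H]2[C@@H](c3cc(OC)c(O[Si](C(C)C)(C(C)C)C(C)C)c(OC)c3)OC[C@H]12 | intermediate
14 | (3aR,4S,6aR)-4-{3,5-dimethoxy-4-[(triisopropylsilyl)oxy]phenyl}-1-(4-hydroxy-3,5-dimethoxyphenyl)tetrahydro-1H,3H-furo[3,4-c]furan-1-ol (configuration at C-1 undefined) | COc1cc(cc(OC)c1O)C1(O)OC[C@@H]2[C@@H](c3cc(OC)c(O[Si](C(C)C)(C(C)C)C(C)C)c(OC)c3)OC[C@H]12 | intermediate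
15 | [(2S,3R,4R)-2-{3,5-dimethoxy-4-[(triisopropylsilyl)oxy]phenyl}-3-(hydroxymethyl)oxolan-4-yl](4-hydroxy-3,5-dimethoxyphenyl)methanone | COc1cc(C(=O)[C@H]2CO[C@H](c3cc(OC)c(O[Si](C(C)C)(C(C)C)C(C)C)c(OC)c3)[C@H]2CO)cc(OC)c1O | intermediate
16 | ciwujiatone, (4-hydroxy-3,5-dimethoxyphenyl)[(2S,3R,4R)-2-(4-hydroxy-3,5-dimethoxyphenyl)-3-(hydroxymethyl)oxolan-4-yl]methanone | COc1cc(C(=O)[C@H]2CO[C@H](c3cc(OC)c(O)c(OC)c3)[C@H]2CO)cc(OC)c1O | target

**Step count**

Total: 11 steps. Longest linear sequence: 8 steps (steps 1–3 or 4–6, then 7–11).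

**Steps most likely to fail, with fallbacks**

1. Step 8. What may go wrong: loss of the benzylic titanium species by protonation or elimination before iodine captures it, incomplete closure of ring D, and erosion of the 3,4-cis facial selectivity of the radical closure. Fallback, from 8 back to 13: the Cp2TiCl cyclisation of 8 is run with aqueous acid work-up in place of iodine, the better-precedented variant for 2-aryl-3-hydroxymethyl-4-benzyl oxolanes, and should give the monocyclic alcohol [(2S,3R,4R)-4-[4-(benzyloxy)-3,5-dimethoxybenzyl]-2-{3,5-dimethoxy-4-[(triisopropylsilyl)oxy]phenyl}oxolan-3-yl]methanol F1. Hydrogenolysis (H2, Pd/C, EtOAc) should then give the phenol 4-{[(2S,3R,4R)-2-{3,5-dimethoxy-4-[(triisopropylsilyl)oxy]phenyl}-3-(hydroxymethyl)oxolan-4-yl]methyl}-2,6-dimethoxyphenol F2. DDQ (1 equiv, dry CH2Cl2, 0 °C) oxidises the para-alkylphenol to its quinone methide, which the cis CH2OH captures to close ring D and give 13. Ring D is thus made by quinone methide etherification and not by iodide displacement. Only the 3,4-cis isomer can close to the cis-fused bicycle, so a 3,4-trans epimer is left behind and separated.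

2. Step 10. What may go wrong: over-oxidation of the free syringyl phenol (ipso attack with loss of the side chain as a benzoquinone), hydride abstraction at the silyl-protected ring, or incomplete hydrolysis. Fallback, from 13 back to 15: oxidation and hydrolysis are separated. Ag2O in dry MeOH should oxidise the phenol to the alkoxy-substituted quinone methide, which methanol captures to give the mixed methyl ketal 4-[(3aR,4S,6aR)-4-{3,5-dimethoxy-4-[(triisopropylsilyl)oxy]phenyl}-1-methoxytetrahydro-1H,3H-furo[3,4-c]furan-1-yl]-2,6-dimethoxyphenol F3. After removal of the silver salts, PPTS in wet acetone hydrolyses F3 to 15, so the ketone never meets the oxidant.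

3. Step 7. What may go wrong: Payne rearrangement of the alkoxide of 4, silyl transfer from the aryl silyl ether to the alkoxide, and ionisation or polymerisation of bromide 7. Fallback, from 6 and 4 back to 8: Tsuji–Trost allylic etherification. Alcohol 6 is acylated (ClCO2Me, pyridine, CH2Cl2) to the branched carbonate 1-[4-(benzyloxy)-3,5-dimethoxyphenyl]prop-2-en-1-yl methyl carbonate F4. The zinc alkoxide of 4 (Et2Zn, 0.5 equiv, THF) and Pd(PPh3)4 (zerovalent palladium, 5 mol%) should then give 8, because the alkoxide attacks the 1-aryl-π-allyl palladium complex at its unsubstituted terminus to give the linear E ether. The stereocentre of 4 is untouched, and neither a free bromide nor a sodium alkoxide is involved.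

**Further compounds**

F1 | step 8 | [(2S,3R,4R)-4-[4-(benzyloxy)-3,5-dimethoxybenzyl]-2-{3,5-dimethoxy-4-[(triisopropylsilyl)oxy]phenyl}oxolan-3-yl]methanol | COc1cc(C[C@H]2CO[C@H](c3cc(OC)c(O[Si](C(C)C)(C(C)C)C(C)C)c(OC)c3)[C@H]2CO)cc(OC)c1OCc1ccccc1
F2 | step 8 | 4-{[(2S,3R,4R)-2-{3,5-dimethoxy-4-[(triisopropylsilyl)oxy]phenyl}-3-(hydroxymethyl)oxolan-4-yl]methyl}-2,6-dimethoxyphenol | COc1cc(C[C@H]2CO[C@H](c3cc(OC)c(O[Si](C(C)C)(C(C)C)C(C)C)c(OC)c3)[C@H]2CO)cc(OC)c1O
F3 | step 10 | 4-[(3aR,4S,6aR)-4-{3,5-dimethoxy-4-[(triisopropylsilyl)oxy]phenyl}-1-methoxytetrahydro-1H,3H-furo[3,4-c]furan-1-yl]-2,6-dimethoxyphenol (configuration at C-1 undefined) | COc1cc(cc(OC)c1O)C1(OC)OC[C@@H]2[C@@H](c3cc(OC)c(O[Si](C(C)C)(C(C)C)C(C)C)c(OC)c3)OC[C@H]12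
F4 | step 7 | 1-[4-(benzyloxy)-3,5-dimethoxyphenyl]prop-2-en-1-yl methyl carbonate (racemic) | COC(=O)OC(C=C)c1cc(OC)c(OCc2ccccc2)c(OC)c1
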